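## The problem

Target **16** is an isoflavone. Ring A carries hydroxyls at C5 and C7, ring C is the 4-pyranone, and ring B is bonded through C1' to C3. Ring B bears a hydroxyl at C3', a methoxyl at C4' and, at C5', the chain C5'–Cα=Cβ–Cγ(CH3)=CH2. There is no stereocentre. The only stereochemical element is the E geometry of Cα=Cβ, and nothing in the molecule can steer it, so the reaction that creates this alkene must fix it. Ring A has the symmetrical oxygen pattern of phloroglucinol, so closure of ring C raises no regiochemical question. Ring B is harder: the carbon chain sits ortho to the methoxyl and meta to the hydroxyl, a position that electrophilic substitution of a 3-hydroxy-4-methoxyphenyl unit does not reach. The handle for the chain must therefore be placed while the C4' oxygen is still a free phenol, and the methyl group moved afterwards.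

Several groups are fragile. The 2-substituted 1,3-diene is protonated at its terminal CH2 to a tertiary, doubly conjugated cation, so it does not tolerate acid, hydrogenation or oxidants. The three phenols include an acidic 7-hydroxyl and a chelated 5-hydroxyl. C2 of the chromone is opened by hydroxide, alkoxide or amines on heating. The 4'-methyl ether must outlast any ether cleavage.

The feature that invites the key step is the Cβ–Cγ single bond. It joins two sp2 carbons, an E-styryl unit on ring B and an isopropenyl unit, so it can be made by cross-coupling under weak base as the last operation.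

## Retrosynthesis

**Cβ–Cγ (16 ⇒ 14 + 15).** The diene is cut at its central single bond into the E-alkenylboronate **14** and 2-bromopropene **15**. The neighbouring cuts are weaker. Cutting C5'–Cα would need arylation of a free diene, which has regiochemical ambiguity and exposes the diene to hot palladium hydride. Cutting Cα=Cβ would need an allylic ylide and gives no E control. Cutting Cγ=CH2 would need an elimination under acid or activation. The chosen cut uses a commercial three-carbon half, fixes the geometry beforehand in the boronate, and forms the sensitive diene last, with no protecting group to remove afterwards. Boron is placed on the styryl half because that half can be made in one step from an aryl bromide. The forward reaction must retain the alkene geometry and outrun protodeboronation.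

**Acetates and C5'–Cα (14 ⇒ 13 ⇒ 11 + 12).** The triol **14** comes from its triacetate **13** by base-only deacylation, which a pinacol alkenylboronate tolerates. **13** is cut at C5'–Cα into aryl bromide **11** and vinylboronate **12**; forward, this is a Heck arylation in which the C–B bond is a spectator. Routes to the alkenylboronate through an arylalkyne or an aryl aldehyde would each cost extra steps on ring B. Acetates are chosen because they quiet the three acidic phenols during the amine-mediated palladium step and come off without acid.

**Ring C (11 ⇒ 10 ⇒ 9 ⇒ 7 + 8).** Triacetate **11** is the peracetylated bromo isoflavone **10**. Ring C of **10** is opened at O1–C2 and C2–C3, removing C2 as a one-carbon electrophile and exposing deoxybenzoin **9**. **9** is cut at C4–C4a into arylacetic acid **7** and phloroglucinol **8**. Because **8** is symmetrical, acylation and ring closure each have one possible outcome. Both reactions tolerate free phenols, so the two can share one flask without protecting groups.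

**One-carbon homologation (7 ⇒ 5 ⇒ 3 + 4).** Acid **7** has one carbon more than aldehyde **3**. The azlactone route bonds the aldehyde carbon to the α-carbon of N-acetylglycine **4**, giving **5**, and then degrades the glycine carboxyl. It tolerates the phenol, which is transiently acetylated. A benzylic halide and cyanide route would need separate phenol protection, because a free phenol next to a benzylic halide invites self-alkylation.

**Methyl transposition (3 ⇒ 2 ⇒ 1).** Aldehyde **3** has the bromine ortho to the methoxyl, a pattern not reached by direct bromination. 5-Bromovanillin **1** has the bromine in the right place but the methyl on the wrong oxygen. Demethylation to catechol **2** and re-methylation at the more acidic 4-hydroxyl (para to the formyl group, ortho to bromine) corrects this in two steps.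

## Roads not taken

**Alternative 1:** Aryne annulation. Ring C is cut at O1–C8a and C4–C4a. Fluoride would release 3,5-bis(benzyloxy)benzyne from 3,5-bis(benzyloxy)-2-(trimethylsilyl)phenyl triflate A1. The enolate oxygen of methyl 2-[3-(benzyloxy)-5-bromo-4-methoxyphenyl]-3-oxopropanoate A2 would add at the aryne carbon remote from the flanking benzyloxy group, and the resulting aryl anion would acylate on the ester to give 5,7-bis(benzyloxy)-3-[3-(benzyloxy)-5-bromo-4-methoxyphenyl]chromen-4-one A3.

- Merits: rings A and B are joined and ring C closed in one operation near room temperature, and the alkoxy group directs the regiochemistry. In convergence this road is better than the chosen one.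
- Weak points: A1 needs several steps of its own (partial benzylation, ortho-halogenation, silyl transfer, triflation). A2 still needs the homologated ring B acid of the chosen route plus esterification, benzylation and formylation. The ambident enolate can also react at carbon, leading to insertion into the C–C bond instead of annulation.
- Protecting groups: the benzyl ethers of A3 cannot be removed by hydrogenolysis without cleaving the aryl C–Br bond. They cannot be kept to the end either, since neither hydrogenolysis nor a boron trihalide would spare the diene.
- Comparison: the chosen plan sets against the convergence of this road unprotected phloroglucinol **8**, a one-flask ring construction and a base-only end game.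

**Alternative 2:** Intramolecular Wittig olefination of an aryl formate. Ring C is cut at C2=C3. The acyl phosphorane 2-{[3-bromo-4-methoxy-5-(methoxymethoxy)phenyl](triphenylphosphoranylidene)acetyl}-3,5-bis(methoxymethoxy)phenyl formate A4 would attack its own ortho formate carbonyl and give 3-[3-bromo-4-methoxy-5-(methoxymethoxy)phenyl]-5,7-bis(methoxymethoxy)chromen-4-one A5.

- Merits: the closure is neutral and regiochemically unambiguous. No Lewis acid or electrophilic formylating agent comes near the electron-rich ring A, and in that respect it is milder than the chosen ring closure.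
- Weak points: A4 has the same deoxybenzoin skeleton as **9**, so all the early steps are still needed. On top come methoxymethyl protection, α-bromination, phosphonium salt and ylide formation and O-formylation, and the Wittig step releases stoichiometric triphenylphosphine oxide. The ylide is doubly stabilised and hindered by the α-aryl group, so the olefination of an ester carbonyl is not assured. The methoxymethyl ethers need acid for removal, which is harmless at A5 but forces a protecting-group exchange before the diene is built.
- Comparison: the chosen plan reaches the same ring from **9** in the flask where **9** is formed; the boron chelate of the ketone keeps formylation at the methylene.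

**Alternative 3:** Flavanone to isoflavone by oxidative 2,3-aryl migration. The C3–C1' bond is cut. The flavanone 5,7-diacetoxy-2-(3-acetoxy-5-bromo-4-methoxyphenyl)chroman-4-one A6 (racemic) would be oxidised at C3 by PhI(OH)OTs. Ring B would shift from C2 to C3 with assistance from the ring oxygen, and loss of the C3 proton would give 5,7-diacetoxy-3-(3-acetoxy-5-bromo-4-methoxyphenyl)chromen-4-one A7, which is the same compound as **11**.

- Merits: this road is better in one respect. A6 is built from aldehyde **3** by aldol chemistry, so the homologation (steps 3 and 4) is not needed, and A7 enters the same end game.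
- Weak points: aryl migration competes with dehydrogenation to the flavone and with ring contraction. The migrating ring is helped by its para-methoxyl but slowed by the meta bromine and acetoxy groups. The aldol condensation on a phloroglucinol ketone needs protecting groups that must later be exchanged for acetates, which uses up part of the saving. The trivalent iodine oxidant also acts next to an oxygen-rich ring.
- Comparison: the chosen plan accepts two more steps on ring B in exchange for a ring C construction with no competing pathway.

Key step: step 9

## Route

Remark on the chemistry: ring B is numbered with C1' bonded to C3, the hydroxyl at C3', the methoxyl at C4' and the diene at C5'. BF3·OEt2 in step 5 serves as solvent and Lewis acid and is regarded as unchanged.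

Step 1
Reactants: 1 5-bromovanillin (3-bromo-4-hydroxy-5-methoxybenzaldehyde)
Product: 2 3-bromo-4,5-dihydroxybenzaldehyde
Conditions: AlCl3, pyridine, CH2Cl2, reflux; then aq HCl
Reagents that add atoms: none
Why: AlCl3 chelates the ortho-hydroxy-methoxy pair and activates only that methyl ether, which pyridine dealkylates (Lewis acid-mediated aryl methyl ether cleavage); the aldehyde and the aryl bromide are untouched.

Step 2
Reactants: 2 3-bromo-4,5-dihydroxybenzaldehyde
Product: 3 3-bromo-5-hydroxy-4-methoxybenzaldehyde
Conditions: MeI (1.05 equiv), Li2CO3, DMF, 40 °C
Reagents that add atoms: iodomethane, CI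
Why: The 4-hydroxyl, para to the formyl group and ortho to bromine, is the more acidic phenol, so a weak carbonate base forms only that phenoxide and one equivalent of MeI alkylates it (regioselective Williamson etherification, as known for 3,4-dihydroxybenzaldehydes).

Step 3
Reactants: 3 3-bromo-5-hydroxy-4-methoxybenzaldehyde; 4 N-acetylglycine
Product: 5 (Z)-4-[(3-acetoxy-5-bromo-4-methoxyphenyl)methylidene]-2-methyl-1,3-oxazol-5(4H)-one
Conditions: NaOAc, Ac2O, 110 °C
Reagents that add atoms: acetic anhydride, CC(=O)OC(C)=O
Why: Erlenmeyer–Plöchl azlactone synthesis: N-acetylglycine cyclises to 2-methyloxazol-5(4H)-one, which condenses with the aldehyde by aldol addition and dehydration to the thermodynamically preferred Z-alkylidene azlactone, while the phenol is acetylated by the medium.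

Step 4
Reactants: 5 (Z)-4-[(3-acetoxy-5-bromo-4-methoxyphenyl)methylidene]-2-methyl-1,3-oxazol-5(4H)-one
Product: 7 2-(3-bromo-5-hydroxy-4-methoxyphenyl)acetic acid, via arylpyruvic acid 6 (not isolated)
Conditions: 10% aq NaOH, reflux, N2; then 30% H2O2, 5–10 °C; then HCl to pH 1
Reagents that add atoms: water (from aqueous NaOH), O; hydrogen peroxide, OO
Why: Hot aqueous hydroxide opens the azlactone and hydrolyses the enamide and the aryl acetate to the arylpyruvate, which cold alkaline H2O2 cleaves by oxidative decarboxylation of the α-keto acid; this is the classical azlactone route to hydroxy- and methoxyphenylacetic acids, and the unactivated aryl bromide is inert to hydroxide.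

Step 5
Reactants: 7 2-(3-bromo-5-hydroxy-4-methoxyphenyl)acetic acid; 8 phloroglucinol (benzene-1,3,5-triol)
Product: 10 3-(3-bromo-5-hydroxy-4-methoxyphenyl)-5,7-dihydroxy-4H-chromen-4-one, via deoxybenzoin 9 (not isolated)
Conditions: BF3·OEt2, 85 °C; then DMF, MsCl, 50 → 75 °C; then aq NaOAc
Reagents that add atoms: N,N-dimethylformamide, CN(C)C=O
Why: BF3·OEt2 promotes Friedel–Crafts C-acylation of symmetrical phloroglucinol by the free acid; the iminium salt from DMF and MsCl (a Vilsmeier-type reagent) then formylates the activated methylene of the boron-chelated deoxybenzoin, and an ortho-hydroxyl adds with loss of dimethylamine to close ring C (one-pot deoxybenzoin route to polyhydroxyisoflavones). The two ortho-hydroxyls are equivalent, so only one isoflavone can form.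

Step 6
Reactants: 10 3-(3-bromo-5-hydroxy-4-methoxyphenyl)-5,7-dihydroxy-4H-chromen-4-one
Product: 11 3-(3-acetoxy-5-bromo-4-methoxyphenyl)-4-oxo-4H-chromene-5,7-diyl diacetate
Conditions: Ac2O, pyridine, DMAP (cat.), 25 → 40 °C
Reagents that add atoms: acetic anhydride, CC(=O)OC(C)=O
Why: Acyl-transfer catalysis by DMAP acetylates all three phenols, including the hydrogen-bonded 5-hydroxyl; the acetates mask the acidic phenols for the palladium step and give a soluble, easily purified bromide.

Step 7
Reactants: 11 3-(3-acetoxy-5-bromo-4-methoxyphenyl)-4-oxo-4H-chromene-5,7-diyl diacetate; 12 vinylboronic acid pinacol ester (2-ethenyl-4,4,5,5-tetramethyl-1,3,2-dioxaborolane)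
Product: 13 (E)-3-{3-acetoxy-4-methoxy-5-[2-(4,4,5,5-tetramethyl-1,3,2-dioxaborolan-2-yl)ethenyl]phenyl}-4-oxo-4H-chromene-5,7-diyl diacetate
Conditions: Pd(OAc)2 (5 mol %), [HP(t-Bu)3]BF4 (10 mol %), Cy2NMe, toluene, 85 °C
Reagents that add atoms: none
Why: Mizoroki–Heck reaction of a vinylboronate: zerovalent palladium carrying the bulky electron-rich phosphine inserts into the aryl C–Br bond, carbopalladation places the aryl group on the terminal carbon and syn β-hydride elimination gives the E-alkenylboronate. Under anhydrous conditions with a tertiary amine the boron is not activated, so Suzuki-type vinyl transfer is suppressed and the aryl acetates stay in place.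

Step 8
Reactants: 13 (E)-3-{3-acetoxy-4-methoxy-5-[2-(4,4,5,5-tetramethyl-1,3,2-dioxaborolan-2-yl)ethenyl]phenyl}-4-oxo-4H-chromene-5,7-diyl diacetate
Product: 14 (E)-5,7-dihydroxy-3-{3-hydroxy-4-methoxy-5-[2-(4,4,5,5-tetramethyl-1,3,2-dioxaborolan-2-yl)ethenyl]phenyl}-4H-chromen-4-one
Conditions: K2CO3, MeOH/THF, 0 °C → rt, N2; then pH 5 phosphate buffer
Reagents that add atoms: none
Why: Base-mediated transesterification of the three aryl acetates by methanol; the pinacol alkenylboronate tolerates brief exposure to carbonate in methanol, and the 7-phenoxide formed first deactivates C2 of the chromone toward methoxide.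

Step 9
Reactants: 14 (E)-5,7-dihydroxy-3-{3-hydroxy-4-methoxy-5-[2-(4,4,5,5-tetramethyl-1,3,2-dioxaborolan-2-yl)ethenyl]phenyl}-4H-chromen-4-one; 15 2-bromopropene
Product: 16 (E)-5,7-dihydroxy-3-[3-hydroxy-4-methoxy-5-(3-methylbuta-1,3-dien-1-yl)phenyl]-4H-chromen-4-one (the target)
Conditions: Pd(PPh3)4 (5 mol %), K2CO3 (6 equiv), 15 (3 equiv), 1,4-dioxane/H2O 4:1, degassed, sealed tube, 65 °C; then pH 5 phosphate buffer
Reagents that add atoms: none
Why: Zerovalent palladium from Pd(PPh3)4 inserts into the C(sp2)–Br bond of 2-bromopropene to give an isopropenyl complex of divalent palladium. Carbonate and water turn the pinacol boronate into its hydroxyboronate, which transfers the E-styryl group to palladium with retention of geometry. Reductive elimination then forms the Cβ–Cγ bond and returns zerovalent palladium. The closest known reaction type is the Suzuki–Miyaura coupling of (E)-alkenyl pinacol boronates with alkenyl bromides to give 1,3-dienes. No ring is closed and no stereocentre is created; the E geometry of Cα=Cβ was set in step 7 and is carried through by the stereoretentive transmetalation. The step needs cross-coupling to outrun protodeboronation and needs ring C to survive aqueous base. Excess volatile bromide in a sealed vessel and a fast oxidative addition serve the first need, and the 7-phenoxide, which makes C2 electron-rich, serves the second. **14** has no other carbon–halogen bond, the phenols are spectators as phenoxides, and buffering to pH 5 on work-up keeps the diene away from acid.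

## Compound list

1 | 5-bromovanillin (3-bromo-4-hydroxy-5-methoxybenzaldehyde) | COc1cc(C=O)cc(Br)c1O | starting material
2 | 3-bromo-4,5-dihydroxybenzaldehyde | O=Cc1cc(O)c(O)c(Br)c1 | intermediate
3 | 3-bromo-5-hydroxy-4-methoxybenzaldehyde | COc1c(Br)cc(C=O)cc1O | intermediate
4 | N-acetylglycine | CC(=O)NCC(=O)O | starting material
5 | (Z)-4-[(3-acetoxy-5-bromo-4-methoxyphenyl)methylidene]-2-methyl-1,3-oxazol-5(4H)-one | CC1=N/C(=C\c2cc(Br)c(OC)c(OC(C)=O)c2)C(=O)O1 | intermediate
6 | 3-(3-bromo-5-hydroxy-4-methoxyphenyl)-2-oxopropanoic acid | COc1c(Br)cc(CC(=O)C(=O)O)cc1O | intermediate (not isolated)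
7 | 2-(3-bromo-5-hydroxy-4-methoxyphenyl)acetic acid | COc1c(Br)cc(CC(=O)O)cc1O | intermediate
8 | phloroglucinol (benzene-1,3,5-triol) | Oc1cc(O)cc(O)c1 | starting material
9 | 2-(3-bromo-5-hydroxy-4-methoxyphenyl)-1-(2,4,6-trihydroxyphenyl)ethan-1-one | COc1c(Br)cc(CC(=O)c2c(O)cc(O)cc2O)cc1O | intermediate (not isolated)
10 | 3-(3-bromo-5-hydroxy-4-methoxyphenyl)-5,7-dihydroxy-4H-chromen-4-one | COc1c(Br)cc(-c2coc3cc(O)cc(O)c3c2=O)cc1O | intermediate
11 | 3-(3-acetoxy-5-bromo-4-methoxyphenyl)-4-oxo-4H-chromene-5,7-diyl diacetate | COc1c(Br)cc(-c2coc3cc(OC(C)=O)cc(OC(C)=O)c3c2=O)cc1OC(C)=O | intermediate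
12 | vinylboronic acid pinacol ester (2-ethenyl-4,4,5,5-tetramethyl-1,3,2-dioxaborolane) | C=CB1OC(C)(C)C(C)(C)O1 | starting material
13 | (E)-3-{3-acetoxy-4-methoxy-5-[2-(4,4,5,5-tetramethyl-1,3,2-dioxaborolan-2-yl)ethenyl]phenyl}-4-oxo-4H-chromene-5,7-diyl diacetate | COc1c(/C=C/B2OC(C)(C)C(C)(C)O2)cc(-c2coc3cc(OC(C)=O)cc(OC(C)=O)c3c2=O)cc1OC(C)=O | intermediate
14 | (E)-5,7-dihydroxy-3-{3-hydroxy-4-methoxy-5-[2-(4,4,5,5-tetramethyl-1,3,2-dioxaborolan-2-yl)ethenyl]phenyl}-4H-chromen-4-one | COc1c(/C=C/B2OC(C)(C)C(C)(C)O2)cc(-c2coc3cc(O)cc(O)c3c2=O)cc1O | intermediate
15 | 2-bromopropene | C=C(C)Br | starting material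
16 | (E)-5,7-dihydroxy-3-[3-hydroxy-4-methoxy-5-(3-methylbuta-1,3-dien-1-yl)phenyl]-4H-chromen-4-one | C=C(C)/C=C/c1cc(-c2coc3cc(O)cc(O)c3c2=O)cc(O)c1OC | target

## Step count and risk

Total step count: 9. Longest linear sequence: 9 steps, from **1** to **16**; **4**, **8**, **12** and **15** enter as purchased reagents.

**Step 9 (key step).** The most likely failure is protodeboronation of the phenoxide-bearing alkenylboronate before transmetalation. Other risks are loss of the volatile bromide from the reaction zone, thermal oligomerisation of the diene, and hydroxide addition at C2 that opens ring C. The fallback gives up boron and builds the diene by arylation and elimination. It sets out from **11** and comes back at **16**.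
- A Mizoroki–Heck reaction of **11** with 2-methylbut-3-en-2-ol (Pd(OAc)2, P(o-tol)3, Et3N, DMF, 100 °C) should give the tertiary allylic alcohol (E)-3-[3-acetoxy-5-(3-hydroxy-3-methylbut-1-en-1-yl)-4-methoxyphenyl]-4-oxo-4H-chromene-5,7-diyl diacetate F1.
- MsCl and Et3N in CH2Cl2 should dehydrate it through the tertiary mesylate toward the only available methyl hydrogens, giving (E)-3-[3-acetoxy-4-methoxy-5-(3-methylbuta-1,3-dien-1-yl)phenyl]-4-oxo-4H-chromene-5,7-diyl diacetate F2.
- K2CO3 in MeOH at 0 °C, as in step 8, should then remove the acetates without acid and give **16**.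

**Step 7.** The risks are transfer of the vinyl group through C–B transmetalation instead of carbopalladation, slow oxidative addition into the electron-rich ortho-methoxy aryl bromide, and partial acetyl loss at 85 °C. The fallback separates vinylation from borylation. It sets out from **11** and comes back at **13**.
- Stille coupling with tributyl(vinyl)stannane (Pd(PPh3)4, toluene, 100 °C) should give 3-(3-acetoxy-5-ethenyl-4-methoxyphenyl)-4-oxo-4H-chromene-5,7-diyl diacetate F3.
- Cross-metathesis of F3 with **12** using the second-generation Grubbs catalyst RuCl2(=CHPh)(PCy3)(H2IMes) in CH2Cl2 at 40 °C should give **13** with E selectivity.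

**Step 8.** The risks are methoxide-induced protodeboronation or exchange at boron, conjugate addition of methoxide at C2 before the 7-acetate is cleaved, and slow removal of the 5-acetate. The fallback drops the separate deprotection. It sets out from **13** and comes back at **16**: **13** enters the conditions of step 9 with additional K2CO3 and some MeOH as co-solvent. The acetates are then hydrolysed in the coupling flask and **14** exists only in solution. This fallback makes no new compound (F0).

**Step 5.** The risks are O-acylation or incomplete C-acylation of phloroglucinol, and sulfonylation or formylation of free phenols and of ring A by the iminium reagent. The fallback separates the two events and closes the ring through an enamine instead of a Vilsmeier-type formylation. It sets out from **9**, isolated after the BF3·OEt2 acylation of **8** with **7**, and comes back at **10**. N,N-Dimethylformamide dimethyl acetal in THF at 60 °C should convert the active methylene into the enaminone (E)-2-(3-bromo-5-hydroxy-4-methoxyphenyl)-3-(dimethylamino)-1-(2,4,6-trihydroxyphenyl)prop-2-en-1-one F4. On mild acidification F4 should close ring C with loss of dimethylamine to give **10**.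

## Further compounds

F1 | step 9 | (E)-3-[3-acetoxy-5-(3-hydroxy-3-methylbut-1-en-1-yl)-4-methoxyphenyl]-4-oxo-4H-chromene-5,7-diyl diacetate | COc1c(/C=C/C(C)(C)O)cc(-c2coc3cc(OC(C)=O)cc(OC(C)=O)c3c2=O)cc1OC(C)=O
F2 | step 9 | (E)-3-[3-acetoxy-4-methoxy-5-(3-methylbuta-1,3-dien-1-yl)phenyl]-4-oxo-4H-chromene-5,7-diyl diacetate | C=C(C)/C=C/c1cc(-c2coc3cc(OC(C)=O)cc(OC(C)=O)c3c2=O)cc(OC(C)=O)c1OC
F3 | step 7 | 3-(3-acetoxy-5-ethenyl-4-methoxyphenyl)-4-oxo-4H-chromene-5,7-diyl diacetate | C=Cc1cc(-c2coc3cc(OC(C)=O)cc(OC(C)=O)c3c2=O)cc(OC(C)=O)c1OC
F0 | step 8 | none | none
F4 | step 5 | (E)-2-(3-bromo-5-hydroxy-4-methoxyphenyl)-3-(dimethylamino)-1-(2,4,6-trihydroxyphenyl)prop-2-en-1-one | CN(C)/C=C(\c1cc(O)c(OC)c(Br)c1)C(=O)c1c(O)cc(O)cc1O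
A1 | alternative 1 | 3,5-bis(benzyloxy)-2-(trimethylsilyl)phenyl trifluoromethanesulfonate | C[Si](C)(C)c1c(OCc2ccccc2)cc(OCc2ccccc2)cc1OS(=O)(=O)C(F)(F)F
A2 | alternative 1 | methyl 2-[3-(benzyloxy)-5-bromo-4-methoxyphenyl]-3-oxopropanoate (enolisable, no fixed configuration) | COC(=O)C(C=O)c1cc(Br)c(OC)c(OCc2ccccc2)c1
A3 | alternative 1 | 5,7-bis(benzyloxy)-3-[3-(benzyloxy)-5-bromo-4-methoxyphenyl]chromen-4-one | COc1c(Br)cc(-c2coc3cc(OCc4ccccc4)cc(OCc4ccccc4)c3c2=O)cc1OCc1ccccc1
A4 | alternative 2 | 2-{[3-bromo-4-methoxy-5-(methoxymethoxy)phenyl](triphenylphosphoranylidene)acetyl}-3,5-bis(methoxymethoxy)phenyl formate | O=COc1cc(OCOC)cc(OCOC)c1C(=O)C(c1cc(Br)c(OC)c(OCOC)c1)=P(c1ccccc1)(c1ccccc1)c1ccccc1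
A5 | alternative 2 | 3-[3-bromo-4-methoxy-5-(methoxymethoxy)phenyl]-5,7-bis(methoxymethoxy)chromen-4-one | COCOc1cc(OCOC)c2c(c1)occ(-c1cc(Br)c(OC)c(OCOC)c1)c2=O
A6 | alternative 3 | 5,7-diacetoxy-2-(3-acetoxy-5-bromo-4-methoxyphenyl)chroman-4-one (racemic) | CC(=O)Oc1cc(OC(C)=O)c2c(c1)OC(c1cc(Br)c(OC)c(OC(C)=O)c1)CC2=O
A7 | alternative 3 | 5,7-diacetoxy-3-(3-acetoxy-5-bromo-4-methoxyphenyl)chromen-4-one | CC(=O)Oc1cc(OC(C)=O)c2c(c1)occ(-c1cc(Br)c(OC)c(OC(C)=O)c1)c2=O
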